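Initiator is a conserved count: each unit charged ends as initiator, as spent initiator B, or as one chain begun, and a dead end A holds two chains begun. The two flasks differ in their time.

| setting | west | south-east |
|---|---|---|
| free monomer | 3.0 M | 3.0 M |
| initiator | 150 mM | 150 mM |
| impurity | 49 mM | 49 mM |
| time | 30 min | 50 min |

* which of the two ends with the longer chains by the average number of monomer units in a chain (chains begun, living or dead) ("neither" if they lie within 10%) (west / south-east / neither)
* average number of monomer units in a chain (chains begun, living or dead) at the end, west
* average number of monomer units in a chain (chains begun, living or dead) at the end, south-east

    free monomer + initiator → living end + monomer in chains (k1 = 0.45 M⁻¹ s⁻¹)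
    free monomer + living end → monomer in chains + living end, rate k2*[living end]*[free monomer] (k2 = 0.61 M⁻¹ s⁻¹)
    2 living end → dead end A (k3 = 5.1 M⁻¹ s⁻¹)
    initiator + impurity → spent initiator B (k4 = 100 M⁻¹ s⁻¹)

- for a step with 2 of a species take k times the square, and two of it per event
- the average divides the monomer in chains by the number of chains begun, living and dead together
- run time (west): 30 min

This reckoning first lets every unit of initiator begin a chain and lets the chains grow undisturbed. Free monomer in west then halves in 7.58 s, shorter than the run of 30 min, so the average reaches 20.0.

Termination comes next. A first half-life of 0.654 s for c(living end) is shorter than that monomer half-life, so in this reckoning c(living end) halves before c(free monomer) does. The reciprocal of c(living end) now climbs linearly with time, at twice the termination constant. The logarithm of c(free monomer) falls by the growth constant over twice the termination constant, times the logarithm of one plus that relative climb. For west that fall is 0.474, and the average drops to 8.17.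

The impurity comes last, as the limiting reagent of its side step, with a smaller charge than initiator. Against initiator the impurity has a lifetime of about 0.0667 s, and initiator against monomer has a lifetime of 0.741 s, longer than the impurity's. This reckoning therefore takes the impurity's own amount off the initiator, and the number of chains begun, charged initiator minus charged impurity, 0.101 M, becomes the divisor. The same fall, reckoned from that count, gives 11.4 for west and 12.0 for south-east. These differ by less than the margin, so this reckoning says neither.

The forecast also says neither, but with 23.6 for west and 24.7 for south-east, longer than this reckoning's lengths. Its grounds for the dead chains read: “counted as one chain per pair”.

The simulation gives 11.8 for west and 12.3 for south-east, so the answer is neither, and the forecast's lengths are twice these. West holds 0.0505 M of dead end A at 30.0 min, which with its living ends makes 0.101 M chains begun, against the reckoned 0.101 M. A neighbour of west charged with 0.020 M of impurity has 0.130 M chains begun by the same subtraction. Its 1.25 M of monomer in chains divided by that gives 9.62, and the simulated average is 9.62.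

All constants are invented; no experiment stands behind them.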